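Plan
1. Cuts: C2–Br and C3–S come off first, both being electrophilic substitutions on the pyrrole half. N1 is then masked as N–Ts, and the benzo ring of 4,5,6-tribromo-1-tosylindole is opened at C5–C6 with formal return of HBr.
2. Enabling feature: in the benzo ring, C4, C5 and C6 bear three contiguous bromines and C7 bears hydrogen. C4/C5 can therefore be read as a CBr=CBr2 arm on C3a and C7/C6 as a CH=CHBr arm on C7a, with the C7a=C3a pyrrole bond as the middle of a hexatriene.
3. The arms are cut at C3a–C4 (Sonogashira bond, the alkyne then being brominated twice) and at C7=C6 (Takai olefination of the C7 aldehyde with CHBr3).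
4. Forward order: the pyrrole ring is bought and both arms are grown on it. The six-membered ring closes second (electrocyclization, then HBr loss), and after detosylation SMe goes on C3 and Br on C2.
5. Stereochemistry: the target has no stereocentre. The only stereo elements are the E geometry of the bromovinyl arm (set in the Takai step) and a transient racemic C6 centre that aromatization erases.

Key step: step 6

Remark: indole numbering is used for the atoms of both arms throughout, and compound 1 and anhydrous CrBr2 are taken as purchasable.

Step 1
Reactants: 1 3-bromo-1H-pyrrole-2-carbaldehyde; 2 4-toluenesulfonyl chloride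
Product: 3 3-bromo-1-tosylpyrrole-2-carbaldehyde
Conditions: NaH, THF, 0 °C; then 2, 0 °C to rt
Reagents that add atoms: 4-toluenesulfonyl chloride (2), Cc1ccc(cc1)S(=O)(=O)Cl
Why: N-sulfonylation of the sodium pyrrolide, whose N–H is acidified by the 2-formyl group, is a standard protection, and the tosyl group also shields the ring from Br2, NBS and HBr and weakens the pyrrole aromaticity that step 6 must give up.

Step 2
Reactants: 3 3-bromo-1-tosylpyrrole-2-carbaldehyde; 4 trimethylsilylacetylene
Product: 5 1-tosyl-3-[(trimethylsilyl)ethynyl]pyrrole-2-carbaldehyde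
Conditions: Pd(PPh3)2Cl2 (cat.), CuI (cat.), Et3N, THF, 55 °C, Ar
Reagents that add atoms: trimethylsilylacetylene (4), C#C[Si](C)(C)C
Why: In this Sonogashira coupling the C–Br bond sits next to the formyl group on an electron-poor N-sulfonylpyrrole, so oxidative addition to zerovalent palladium should be easy, and a tertiary amine base leaves the aldehyde and the N–Ts bond untouched.

Step 3
Reactants: 5 1-tosyl-3-[(trimethylsilyl)ethynyl]pyrrole-2-carbaldehyde
Product: 6 3-(bromoethynyl)-1-tosylpyrrole-2-carbaldehyde
Conditions: NBS, AgNO3 (cat.), dry acetone, rt, dark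
Reagents that add atoms: N-bromosuccinimide, O=C1CCC(=O)N1Br
Why: Silver-catalysed bromodesilylation of an alkynylsilane with NBS is the standard one-step entry to 1-bromoalkynes and should leave the aldehyde and the deactivated pyrrole C–H positions alone.

Step 4
Reactants: 6 3-(bromoethynyl)-1-tosylpyrrole-2-carbaldehyde
Product: 7 3-(1,2,2-tribromovinyl)-1-tosylpyrrole-2-carbaldehyde
Conditions: Br2 (1 equiv), CH2Cl2, 0 °C to rt, dark
Reagents that add atoms: bromine, BrBr
Why: Electrophilic addition of bromine to a 1-bromoalkyne gives the 1,2,2-tribromoalkene with no E/Z question because the terminus carries two bromines, while the ring bearing Ts, CHO and the alkyne is too electron-poor to be brominated at this temperature, and with bromide as the only nucleophile any participation of the formyl oxygen stays reversible.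

Step 5
Reactants: 7 3-(1,2,2-tribromovinyl)-1-tosylpyrrole-2-carbaldehyde; 8 bromoform
Product: 9 2-[(E)-2-bromovinyl]-3-(1,2,2-tribromovinyl)-1-tosylpyrrole
Conditions: CrBr2 (excess), THF, 0 °C to rt, Ar
Reagents that add atoms: bromoform (8), BrC(Br)Br
Why: In the Takai olefination divalent chromium reduces CHBr3 to a geminal dichromium species that adds to the aldehyde and eliminates from the conformer with pyrrolyl and bromine anti, which sets the E geometry, while CrBr2 in place of CrCl2 excludes chloride exchange into the vinyl halide and, without a nickel salt, divalent chromium should not insert into the sp2 C–Br bonds.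

Step 6
Reactants: 9 2-[(E)-2-bromovinyl]-3-(1,2,2-tribromovinyl)-1-tosylpyrrole
Product: 11 4,5,6-tribromo-1-tosylindole, via 4,5,5,6-tetrabromo-1-tosyl-5,6-dihydroindole 10 (not isolated)
Conditions: K2CO3 (powder), BHT (cat.), o-dichlorobenzene (degassed, dilute), 160–180 °C, dark
Reagents that add atoms: none
Why: Proposed new method: heating should bring the C6=C7 arm, the C7a=C3a pyrrole bond and the C4=C5 arm into the helical s-cis,s-cis array of a hexatriene, which closes the six-membered carbocycle by a thermally allowed disrotatory six-electron electrocyclization that forms C5–C6 and gives 10, in which the double bonds lie at C7=C7a, C3a=C4 and C2=C3 and the pyrrole is dearomatized. The closest known reaction type is the thermal electrocyclization of 2,3-divinylpyrroles and 2,3-divinylindoles, followed by dehydrogenation or loss of a leaving group, to give indoles and carbazoles, whereas a triene carrying four bromines has not been shown. In 10 C5 holds two bromines and C6 holds H and Br, so C6 is the only new stereocentre, arises racemic with no control needed and disappears again, and because one of the two C5 bromines always stands anti to the C6 hydrogen, E2 loss of HBr is open in any case, restores both the benzene and the pyrrole sextet and makes the uphill closure irreversible. The selectivity required is loss of HBr rather than bromide-induced loss of Br2 across C5–C6, and it is secured by the acidic allylic C6–H and by an insoluble carbonate in an apolar solvent, which removes bromide from solution as solid KBr. The E geometry turns the C6 bromine outward so that only one bromine (on C5) points into the closing termini, and it places the vinylic C7–H and the C6 bromine syn, so the base should not dehydrobrominate this arm to an alkyne. The tosyl group lowers the aromatic stabilization that is sacrificed, and BHT, darkness and degassing hold back C–Br homolysis at the temperature that the twisted tribromovinyl arm is likely to demand.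

Step 7
Reactants: 11 4,5,6-tribromo-1-tosylindole
Product: 12 4,5,6-tribromo-1H-indole
Conditions: KOH, 1,4-dioxane–H2O, 60 °C; then aq. HCl to pH 6
Reagents that add atoms: none
Why: Basic hydrolysis of an N-sulfonylindole proceeds by hydroxide attack at sulfur, is helped here by an indolide leaving group stabilized by three bromines, and avoids the reductive detosylation methods that would cleave C–Br bonds.

Step 8
Reactants: 12 4,5,6-tribromo-1H-indole
Product: 13 4,5,6-tribromo-3-(methylsulfanyl)-1H-indole
Conditions: MeSSMe, SO2Cl2, CH2Cl2, −20 °C; then 12, CH2Cl2, −40 °C to 0 °C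
Reagents that add atoms: dimethyl disulfide, CSSC (acts as methanesulfenyl chloride, CSCl, made from it in the flask)
Why: Electrophilic C3 sulfenylation of an N–H indole with a sulfenyl chloride is standard, C3 remains the most nucleophilic carbon even in this brominated indole, and one equivalent of reagent at low temperature should stop before a second sulfenylation at C2.

Step 9
Reactants: 13 4,5,6-tribromo-3-(methylsulfanyl)-1H-indole
Product: 14 2,4,5,6-tetrabromo-3-(methylsulfanyl)-1H-indole
Conditions: NBS (1 equiv), dry CH2Cl2, −78 °C to 0 °C, dark
Reagents that add atoms: N-bromosuccinimide, O=C1CCC(=O)N1Br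
Why: In the electrophilic bromination of a 3-substituted indole with NBS the bromine is taken up at C3 or sulfur and passes to C2 through the 3-bromoindolenine before proton loss, C2 being the only open pyrrole position and C7 lying on a ring deactivated by three bromines, and water is excluded so that oxidation at sulfur and hydrolysis of the indolenine cannot compete.

Compound list
1 | 3-bromo-1H-pyrrole-2-carbaldehyde | O=Cc1[nH]ccc1Br | starting material
2 | 4-toluenesulfonyl chloride | Cc1ccc(cc1)S(=O)(=O)Cl | starting material
3 | 3-bromo-1-tosylpyrrole-2-carbaldehyde | Cc1ccc(cc1)S(=O)(=O)n1ccc(Br)c1C=O | intermediate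
4 | trimethylsilylacetylene | C#C[Si](C)(C)C | starting material
5 | 1-tosyl-3-[(trimethylsilyl)ethynyl]pyrrole-2-carbaldehyde | Cc1ccc(cc1)S(=O)(=O)n1ccc(C#C[Si](C)(C)C)c1C=O | intermediate
6 | 3-(bromoethynyl)-1-tosylpyrrole-2-carbaldehyde | Cc1ccc(cc1)S(=O)(=O)n1ccc(C#CBr)c1C=O | intermediate
7 | 3-(1,2,2-tribromovinyl)-1-tosylpyrrole-2-carbaldehyde | Cc1ccc(cc1)S(=O)(=O)n1ccc(C(Br)=C(Br)Br)c1C=O | intermediate
8 | bromoform | BrC(Br)Br | starting material
9 | 2-[(E)-2-bromovinyl]-3-(1,2,2-tribromovinyl)-1-tosylpyrrole | Cc1ccc(cc1)S(=O)(=O)n1ccc(C(Br)=C(Br)Br)c1/C=C/Br | intermediate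
10 | 4,5,5,6-tetrabromo-1-tosyl-5,6-dihydroindole (racemic at C6, not isolated) | Cc1ccc(cc1)S(=O)(=O)N1C=CC2=C(Br)C(Br)(Br)C(Br)C=C12 | intermediate
11 | 4,5,6-tribromo-1-tosylindole | Cc1ccc(cc1)S(=O)(=O)n1ccc2c(Br)c(Br)c(Br)cc21 | intermediate
12 | 4,5,6-tribromo-1H-indole | Brc1cc2[nH]ccc2c(Br)c1Br | intermediate
13 | 4,5,6-tribromo-3-(methylsulfanyl)-1H-indole | CSc1c[nH]c2cc(Br)c(Br)c(Br)c12 | intermediate
14 | 2,4,5,6-tetrabromo-3-(methylsulfanyl)-1H-indole | CSc1c(Br)[nH]c2cc(Br)c(Br)c(Br)c12 | target

Total step count: 9
Longest linear sequence: 9 steps (1 to 14)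

Steps most likely to fail

Step 6. The twisted tribromovinyl arm may not reach the closing geometry below the temperature at which C–Br homolysis, E/Z scrambling or oligomerization take over. Aromatization may also drift toward loss of Br2. The fallback uses only known chemistry and gives up the pyrrole-first order. It sets out from 2 and comes back to the route at 11. Purchased 5-nitro-1H-indole F1 is tosylated with 2 (NaH, DMF, 0 °C) to 5-nitro-1-tosylindole F2. Hydrogenation (H2, Pd/C, EtOAc) gives 1-tosylindol-5-amine F3. The amino group then directs two equivalents of NBS (MeCN, 0 °C) to its two ortho positions C4 and C6, while the sulfonylated pyrrole half stays inert, giving 4,6-dibromo-1-tosylindol-5-amine F4. A Sandmeyer bromination (t-BuONO, CuBr2, MeCN) replaces the amine by the C5 bromine and delivers 11.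

Step 5. Excess divalent chromium may strip bromine reductively from the tribromovinyl arm, and the E selectivity may erode on this crowded aldehyde. The fallback avoids any reducing metal. It sets out from 7 and comes back at 9. A Wittig reaction with tert-butyl (triphenylphosphoranylidene)acetate (toluene, rt to 60 °C) gives tert-butyl (E)-3-[3-(1,2,2-tribromovinyl)-1-tosylpyrrol-2-yl]prop-2-enoate F5. TFA in CH2Cl2 frees (E)-3-[3-(1,2,2-tribromovinyl)-1-tosylpyrrol-2-yl]prop-2-enoic acid F6. A catalytic Hunsdiecker-type bromodecarboxylation (NBS, LiOAc cat., MeCN–H2O) then converts the acrylic acid into the E-bromoalkene 9.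

Step 9. NBS may oxidize the sulfide, adventitious water may capture the bromoindolenine, or traces of acid may cause the sulfenyl group to migrate. The fallback installs the C2 bromine by directed metalation before the sulfur is present. It sets out from 11 and comes back at 14. The sulfonyl-directed C2 metalation of 11 (TMPMgCl·LiCl, THF, −20 °C), quenched with 1,2-dibromo-1,1,2,2-tetrachloroethane, gives 2,4,5,6-tetrabromo-1-tosylindole F7. Hydrolysis as in step 7 gives 2,4,5,6-tetrabromo-1H-indole F8. Sulfenylation of its only open pyrrole position with methanesulfenyl chloride, as in step 8, gives 14.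

Further compounds
F1 | step 6 | 5-nitro-1H-indole (bought, not made) | O=[N+]([O-])c1ccc2[nH]ccc2c1
F2 | step 6 | 5-nitro-1-tosylindole | Cc1ccc(cc1)S(=O)(=O)n1ccc2cc(ccc21)[N+](=O)[O-]
F3 | step 6 | 1-tosylindol-5-amine | Cc1ccc(cc1)S(=O)(=O)n1ccc2cc(N)ccc21
F4 | step 6 | 4,6-dibromo-1-tosylindol-5-amine | Cc1ccc(cc1)S(=O)(=O)n1ccc2c(Br)c(N)c(Br)cc21
F5 | step 5 | tert-butyl (E)-3-[3-(1,2,2-tribromovinyl)-1-tosylpyrrol-2-yl]prop-2-enoate | Cc1ccc(cc1)S(=O)(=O)n1ccc(C(Br)=C(Br)Br)c1/C=C/C(=O)OC(C)(C)C
F6 | step 5 | (E)-3-[3-(1,2,2-tribromovinyl)-1-tosylpyrrol-2-yl]prop-2-enoic acid | Cc1ccc(cc1)S(=O)(=O)n1ccc(C(Br)=C(Br)Br)c1/C=C/C(=O)O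
F7 | step 9 | 2,4,5,6-tetrabromo-1-tosylindole | Cc1ccc(cc1)S(=O)(=O)n1c(Br)cc2c(Br)c(Br)c(Br)cc21
F8 | step 9 | 2,4,5,6-tetrabromo-1H-indole | Brc1cc2c(Br)c(Br)c(Br)cc2[nH]1
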